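Ring C of the flavonol is taken apart at three bonds: C4a–C4, C4–C3 and O1–C2. C4 is a lone carbonyl carbon between the fully substituted C4a of ring A and the C3–C2 unit that carries ring B, so it can be supplied as carbon monoxide. One palladium-catalysed carbonylative alkyne coupling with in situ 6-endo closure therefore assembles the whole flavone. Its precursors are a hexasubstituted ortho-iodophenol (ring A, four methyl ethers) and a terminal arylacetylene (ring B, phenol masked as a benzyl ether). C3 hydroxylation and one Lewis-acid deprotection finish the target.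

Key step: step 5

Remark on the chemistry: the flavone 2,3-epoxide of step 6 forms as a racemate whose configuration is erased on ring opening; the target has no stereocenter, so no stereocontrol is needed anywhere in the route.

Step 1
Reactants: 1 1,2,3,4-tetramethoxybenzene
Product: 4 2,3,4,5-tetramethoxyphenol, via aryllithium 2 (not isolated), via dimethyl arylboronate 3 (not isolated)
Conditions: n-BuLi, TMEDA, THF, 0 °C to rt; B(OMe)3, −78 °C to rt; AcOH, 30% aq. H2O2, 0 °C to rt
Reagents that add atoms: hydrogen peroxide, OO (phenol oxygen of 4); intermediates 2 and 3 only: n-butyllithium, [Li]CCCC, and trimethyl borate, COB(OC)OC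
Why: Methoxy-directed ortho-lithiation at one of the two equivalent free ring positions, borylation and peroxide-induced aryl migration from boron to oxygen (lithiation–borylation–oxidation) should give the phenol with a single remaining ring C–H.

Step 2
Reactants: 4 2,3,4,5-tetramethoxyphenol
Product: 5 2-iodo-3,4,5,6-tetramethoxyphenol
Conditions: N-iodosuccinimide, MeCN, 0 °C, dark
Reagents that add atoms: N-iodosuccinimide, O=C1CCC(=O)N1I
Why: Electrophilic aromatic iodination of the strongly activated phenol can occur only at the one unsubstituted carbon, which lies ortho to the hydroxyl, so the site of later carbonyl entry is fixed.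

Step 3
Reactants: 6 3-hydroxy-4,5-dimethoxybenzaldehyde
Product: 7 3-(benzyloxy)-4,5-dimethoxybenzaldehyde
Conditions: BnBr, K2CO3, DMF, rt
Reagents that add atoms: benzyl bromide, BrCc1ccccc1
Why: Williamson etherification of the phenoxide installs a benzyl ether that should tolerate carbonate, amine, CO and dioxirane and leave in the final BCl3 operation.

Step 4
Reactants: 7 3-(benzyloxy)-4,5-dimethoxybenzaldehyde; 8 dimethyl (1-diazo-2-oxopropyl)phosphonate
Product: 10 1-(benzyloxy)-5-ethynyl-2,3-dimethoxybenzene, via diazoalkene 9 (not isolated)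
Conditions: 8, K2CO3, MeOH, 0 °C to rt
Reagents that add atoms: dimethyl (1-diazo-2-oxopropyl)phosphonate 8, COP(=O)(OC)C(=[N+]=[N-])C(C)=O (supplies the terminal alkyne carbon)
Why: Seyferth–Gilbert homologation in the Ohira–Bestmann variant: methanolysis of 8 frees the diazomethylphosphonate anion, its Horner–Wadsworth–Emmons-type addition to the non-enolizable aldehyde gives diazoalkene 9, and loss of N2 with a 1,2-hydride shift gives the terminal alkyne.

Step 5
Reactants: 5 2-iodo-3,4,5,6-tetramethoxyphenol; 10 1-(benzyloxy)-5-ethynyl-2,3-dimethoxybenzene; 11 carbon monoxide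
Product: 14 2-[3-(benzyloxy)-4,5-dimethoxyphenyl]-5,6,7,8-tetramethoxy-4H-chromen-4-one, via ortho-hydroxyaryl ynone 12 (not isolated), via diethylamino enone 13 (not isolated)
Conditions: PdCl2(dppf) (5 mol %; dppf = 1,1'-bis(diphenylphosphino)ferrocene), CO (20 bar), Et2NH, 120 °C, autoclave
Reagents that add atoms: carbon monoxide 11, [C-]#[O+] (C4 and its oxygen); intermediate 13 only: diethylamine, CCNCC
Why: The divalent palladium precatalyst is reduced in situ to zerovalent palladium, which inserts into the C–I bond of 5; CO insertion gives an aroylpalladium species (C4a–C4 bond), and amine-assisted alkynyl transfer from 10 with reductive elimination forms the C4–C3 bond of ynone 12. Diethylamine then adds in conjugate fashion to 12 to give enaminone 13, whose amine-bearing carbon is attacked by the ortho-hydroxyl with expulsion of diethylamine (O1–C2 bond), closing ring C in a 6-endo mode. The closest known reaction type is the palladium-catalysed carbonylative Sonogashira annulation of 2-iodophenols with terminal alkynes to flavones in a secondary amine. No stereocenter is created. Two selectivities are needed: carbonylative over direct alkyne coupling (which would end in a benzofuran), secured by CO pressure and by the doubly ortho-substituted, electron-rich arylpalladium that takes up CO readily; and 6-endo over 5-exo closure (aurone), secured by the enaminone, whose β-carbon is the only electrophilic site within reach of the phenol. The carbonyl position is unambiguous because 5 carries iodine on the single carbon that becomes C4a, next to the hydroxyl that becomes O1.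

Step 6
Reactants: 14 2-[3-(benzyloxy)-4,5-dimethoxyphenyl]-5,6,7,8-tetramethoxy-4H-chromen-4-one
Product: 16 2-[3-(benzyloxy)-4,5-dimethoxyphenyl]-3-hydroxy-5,6,7,8-tetramethoxy-4H-chromen-4-one, via flavone 2,3-epoxide 15 (not isolated)
Conditions: dimethyldioxirane (ca. 0.08 M in acetone, 4 equiv), CH2Cl2, 0 °C to rt; concentrate; p-TsOH·H2O (cat.), CH2Cl2, rt
Reagents that add atoms: dimethyldioxirane, CC1(C)OO1
Why: Dimethyldioxirane is a neutral electrophilic oxidant known to epoxidize the C2–C3 double bond of flavones; acid-catalysed opening of the racemic cis-fused epoxide 15 at C2 and loss of the C3 proton should give the 3-hydroxyflavone, so no stereocenter persists.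

Step 7
Reactants: 16 2-[3-(benzyloxy)-4,5-dimethoxyphenyl]-3-hydroxy-5,6,7,8-tetramethoxy-4H-chromen-4-one
Product: 17 3-demethyldigicitrin, 3,5-dihydroxy-2-(3-hydroxy-4,5-dimethoxyphenyl)-6,7,8-trimethoxy-4H-chromen-4-one
Conditions: BCl3 (1 M in CH2Cl2, 4.5 equiv), pentamethylbenzene (3 equiv), CH2Cl2, −78 to 0 °C; MeOH, then aq. HCl, rt
Reagents that add atoms: none
Why: Chelation-controlled Lewis-acid dealkylation: BCl3 should cleave the aryl benzyl ether at low temperature (benzyl cation trapped by pentamethylbenzene) and then the 5-methyl ether through a six-membered boron chelate with the peri C4 carbonyl, while the non-chelated methyl ethers at C6, C7, C8, C4' and C5' are expected to survive at or below 0 °C.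

Compound list
1 | 1,2,3,4-tetramethoxybenzene | COc1ccc(OC)c(OC)c1OC | starting material
2 | (2,3,4,5-tetramethoxyphenyl)lithium | [Li]c1cc(OC)c(OC)c(OC)c1OC | intermediate (not isolated)
3 | dimethyl (2,3,4,5-tetramethoxyphenyl)boronate | COB(OC)c1cc(OC)c(OC)c(OC)c1OC | intermediate (not isolated)
4 | 2,3,4,5-tetramethoxyphenol | COc1cc(O)c(OC)c(OC)c1OC | intermediate
5 | 2-iodo-3,4,5,6-tetramethoxyphenol | COc1c(O)c(I)c(OC)c(OC)c1OC | intermediate
6 | 3-hydroxy-4,5-dimethoxybenzaldehyde | COc1cc(C=O)cc(O)c1OC | starting material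
7 | 3-(benzyloxy)-4,5-dimethoxybenzaldehyde | COc1cc(C=O)cc(OCc2ccccc2)c1OC | intermediate
8 | dimethyl (1-diazo-2-oxopropyl)phosphonate | COP(=O)(OC)C(=[N+]=[N-])C(C)=O | starting material
9 | 1-(benzyloxy)-5-(2-diazoethenyl)-2,3-dimethoxybenzene | COc1cc(C=C=[N+]=[N-])cc(OCc2ccccc2)c1OC | intermediate (not isolated)
10 | 1-(benzyloxy)-5-ethynyl-2,3-dimethoxybenzene | COc1cc(C#C)cc(OCc2ccccc2)c1OC | intermediate
11 | carbon monoxide | [C-]#[O+] | starting material
12 | 3-[3-(benzyloxy)-4,5-dimethoxyphenyl]-1-(2-hydroxy-3,4,5,6-tetramethoxyphenyl)prop-2-yn-1-one | COc1cc(C#CC(=O)c2c(O)c(OC)c(OC)c(OC)c2OC)cc(OCc2ccccc2)c1OC | intermediate (not isolated)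
13 | 3-[3-(benzyloxy)-4,5-dimethoxyphenyl]-3-(diethylamino)-1-(2-hydroxy-3,4,5,6-tetramethoxyphenyl)prop-2-en-1-one (push–pull alkene, E and Z forms interconvert, geometry not fixed) | CCN(CC)C(=CC(=O)c1c(O)c(OC)c(OC)c(OC)c1OC)c1cc(OC)c(OC)c(OCc2ccccc2)c1 | intermediate (not isolated)
14 | 2-[3-(benzyloxy)-4,5-dimethoxyphenyl]-5,6,7,8-tetramethoxy-4H-chromen-4-one | COc1cc(-c2cc(=O)c3c(OC)c(OC)c(OC)c(OC)c3o2)cc(OCc2ccccc2)c1OC | intermediate
15 | 2,3-epoxide of 14, 1a-[3-(benzyloxy)-4,5-dimethoxyphenyl]-3,4,5,6-tetramethoxy-1a,7a-dihydro-7H-oxireno[2,3-b]chromen-7-one (oxirane cis-fused to ring C, racemic, one enantiomer drawn) | COc1cc(cc(OCc2ccccc2)c1OC)[C@]12O[C@H]1C(=O)c1c(OC)c(OC)c(OC)c(OC)c1O2 | intermediate (not isolated)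
16 | 2-[3-(benzyloxy)-4,5-dimethoxyphenyl]-3-hydroxy-5,6,7,8-tetramethoxy-4H-chromen-4-one | COc1cc(-c2oc3c(OC)c(OC)c(OC)c(OC)c3c(=O)c2O)cc(OCc2ccccc2)c1OC | intermediate
17 | 3-demethyldigicitrin, 3,5-dihydroxy-2-(3-hydroxy-4,5-dimethoxyphenyl)-6,7,8-trimethoxy-4H-chromen-4-one | COc1cc(-c2oc3c(OC)c(OC)c(OC)c(O)c3c(=O)c2O)cc(O)c1OC | target

Total step count: 7. Longest linear sequence: 5 steps (steps 1, 2, 5, 6, 7; the ring B branch through steps 3, 4, 5, 6, 7 is equally long).

Steps most likely to fail

Step 5. Alkynyl transfer may outrun CO uptake, so that direct coupling and cyclization to a benzofuran compete. The aroylpalladium species may also be intercepted by diethylamine, and oxidative addition into the hindered, electron-rich C–I bond may be slow. The fallback leaves the carbonylative route and builds ring C by condensation chemistry; it sets out from 4 and 7 and comes back at 14. Phenol 4 would be C-acetylated at its single free carbon (Ac2O, BF3·OEt2, 60–80 °C, Friedel–Crafts/Fries acylation) to give 1-(2-hydroxy-3,4,5,6-tetramethoxyphenyl)ethan-1-one F1. Claisen–Schmidt condensation of this with aldehyde 7 (KOH, EtOH, rt) should give the chalcone (E)-3-[3-(benzyloxy)-4,5-dimethoxyphenyl]-1-(2-hydroxy-3,4,5,6-tetramethoxyphenyl)prop-2-en-1-one F2. Oxidative cyclization with catalytic I2 in DMSO at 120–130 °C should then close and dehydrogenate ring C to flavone 14.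

Step 7. After the first boron phenoxide forms, a neighbouring methyl ether (C6 or C4') may be dealkylated as well. Alternatively, the 3-hydroxyl may tie up the C4 carbonyl in a five-membered boron chelate and retard 5-O-demethylation. The fallback separates the two deprotections mechanistically; it sets out from 16 and comes back at 17. Hydrogenolysis (H2, 10% Pd/C, EtOAc–MeOH, rt) would remove the benzyl group and give 3-hydroxy-2-(3-hydroxy-4,5-dimethoxyphenyl)-5,6,7,8-tetramethoxy-4H-chromen-4-one F3. The milder, chelation-specific AlCl3 in MeCN (rt to 50 °C, then dilute HCl) would then cleave only the peri 5-methyl ether to give 17.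

Step 6. Epoxidation of the electron-poor C2–C3 double bond may be slow enough that oxidation of the benzylic C–H bonds or of the electron-rich rings, or incomplete conversion, becomes significant. The fallback replaces electrophilic oxidation by C3 metalation–borylation–oxidation; it sets out from 14 and comes back at 16. Deprotonation at C3 with LiN(i-Pr)2 (THF, −78 °C) would give {2-[3-(benzyloxy)-4,5-dimethoxyphenyl]-5,6,7,8-tetramethoxy-4-oxo-4H-chromen-3-yl}lithium F4. Trapping with B(OMe)3 would give dimethyl {2-[3-(benzyloxy)-4,5-dimethoxyphenyl]-5,6,7,8-tetramethoxy-4-oxo-4H-chromen-3-yl}boronate F5. Oxidation in the same flask with H2O2/AcOH (0 °C to rt) should give 16.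

Further compounds
F1 | step 5 | 1-(2-hydroxy-3,4,5,6-tetramethoxyphenyl)ethan-1-one | CC(=O)c1c(O)c(OC)c(OC)c(OC)c1OC
F2 | step 5 | (E)-3-[3-(benzyloxy)-4,5-dimethoxyphenyl]-1-(2-hydroxy-3,4,5,6-tetramethoxyphenyl)prop-2-en-1-one | COc1cc(/C=C/C(=O)c2c(O)c(OC)c(OC)c(OC)c2OC)cc(OCc2ccccc2)c1OC
F3 | step 7 | 3-hydroxy-2-(3-hydroxy-4,5-dimethoxyphenyl)-5,6,7,8-tetramethoxy-4H-chromen-4-one | COc1cc(-c2oc3c(OC)c(OC)c(OC)c(OC)c3c(=O)c2O)cc(O)c1OC
F4 | step 6 | {2-[3-(benzyloxy)-4,5-dimethoxyphenyl]-5,6,7,8-tetramethoxy-4-oxo-4H-chromen-3-yl}lithium | [Li]c1c(-c2cc(OC)c(OC)c(OCc3ccccc3)c2)oc2c(OC)c(OC)c(OC)c(OC)c2c1=O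
F5 | step 6 | dimethyl {2-[3-(benzyloxy)-4,5-dimethoxyphenyl]-5,6,7,8-tetramethoxy-4-oxo-4H-chromen-3-yl}boronate | COB(OC)c1c(-c2cc(OC)c(OC)c(OCc3ccccc3)c2)oc2c(OC)c(OC)c(OC)c(OC)c2c1=O
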